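Conventions and one remark on the chemistry: flavan numbering is used; unprimed locants belong to unit A (rings A, C, B) and primed locants to unit B (rings D, F, E). Bn = benzyl, TBS = tert-butyldimethylsilyl, and "UB-O" is the {(2S,3R,4R)-3,7,8-tris(benzyloxy)-2-[4-(benzyloxy)phenyl]-3,4-dihydro-2H-chromen-4-yl}oxy group, that is alcohol 10 bound through its C4' oxygen. The sense of induction stated for each chiral catalyst is the one expected by analogy with simpler substrates; if it proves opposite, the antipodal ligand is used.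

## The problem

Target 37 is a dimer of two 7,8,4'-trihydroxyflavan-3,4-diols joined only by the C4–O–C4' ether between two secondary benzylic carbons. Unit A is all-cis (2R,3R,4R) and unit B is 2,3-trans-3,4-cis (2S,3R,4R), so the units differ at C2 relative to C3 and one monomer cannot serve for both. Each C–O bond of the linking ether is para to a C7 oxygen and ortho to a ring oxygen, so it ionises easily to a flavan-4-yl cation; acid or Lewis acid late in the route would cleave or scramble the dimer. Nucleophiles add to such cations trans to the C3 oxygen, whereas both units need the 3,4-cis arrangement, so the ether cannot be made by substitution at C4 or C4'. In unit B, C2' and C3' can come from one enantioselective event and C3' can then direct a ketone reduction at C4'. In unit A, C2 and C3 can be set together by an aldol reaction, but C4 has no reliable neighbour control in an open chain and needs a catalyst. Eight hydroxyls, six of them phenolic and four of these in oxidation-prone catechol arrays, must carry groups that leave under neutral conditions at the end. Ring A of unit A has O1 on C8a followed by the C8 and C7 oxygens next to C4a, with hydrogen on C5 and C6. This is the pattern that thermal ring expansion of a 2,3-dialkoxy-4-alkenylcyclobutenone gives, and in that process O1 appears as the only free phenol, ready to close ring C.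

## Retrosynthesis

Target 37 is traced to its octabenzyl ether 36 by cutting eight O–benzyl bonds. Benzyl is chosen because every other step of the route is neutral or basic and hydrogenolysis is the only neutral global deprotection compatible with the acid-labile ether. The forward step must leave the ring-embedded benzylic C–O bonds alone.

Ring C of 36 is opened at O1–C2, giving phenol-alcohol 35 and, one silyl group earlier, phenol 34. Cutting at O1–C2 and not at C4 keeps the sensitive C4 ether untouched during ring closure. The closure is an intramolecular Mitsunobu displacement that inverts C2, so 35 must carry the C2 hydroxyl anti to the C3 benzyloxy group.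

Ring A of 34 is disconnected at C4a–C8a and traced through dienone 33 and dienylketene 32 to cyclobutenone 31. The alternative, a preformed 2,3,4-trioxygenated aryl nucleophile, would need three adjacent oxygens told apart and would place C4 at a benzylic position before the ether exists, inviting ionisation. In 31 the aromatic ring is replaced by a squarate-derived four-membered ring and an E-alkene. The forward reaction needs only heat, an E-alkene and the absence of any free hydroxyl that could capture the ketene.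

Cyclobutenone 31 is cut at the bond between the ring sp3 carbon and the alkene, giving alkenylzirconocene 30 (from alkyne 25) and 4-chlorocyclobutenone 29. The chloride is traced through hydroxycyclobutenone 28 and dibenzyl squarate 27 to squaric acid 26. This coupling is chosen over 1,2-addition of an alkenyllithium to 27 because that would leave an extra oxygen on C6.

Alkyne 25 is traced through aldehyde 24 to the terminal alkene 22 by exchange of the terminal carbon. Alkene 22 is cut at the C4–O bond into allylic carbonate 20 and the unit B alcohol 10. An iridium-catalysed allylic etherification forms this bond at the oxygen of a preformed cis-4-ol and at an allylic, not benzylic, carbon of unit A, so neither flavan-4-yl cation is involved. The forward reaction has to join two hindered partners with catalyst control at C4.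

Carbonate 20 is traced through allylic alcohol 19 and enoate 18 to aldehyde 17, a two-carbon homologation. Aldehyde 17 comes from thioester 16 and aldol adduct 15, which is cut at C2–C3 into silyl ketene thioacetal 13 and 4-(benzyloxy)benzaldehyde 4. An anti glycolate aldol sets C2 and C3 together and gives the anti relationship that the Mitsunobu inversion needs. Thioacetal 13 comes from thioester 12 and benzyloxyacetyl chloride 11.

Alcohol 10 is traced to ketone 9 (C4'–H bond, reduction directed by C3') and to the 3-hydroxyflavanone 8. Ring F of 8 is opened at O1'–C2' to the free-phenol epoxide 7 and its protected form 6, whose epoxide comes from chalcone 5. Chalcone 5 is cut at the C=C bond into acetophenone 3 and aldehyde 4. Acetophenone 3 comes from gallacetophenone 1 through dibenzyl ether 2. Here acid-mediated ring closure is harmless because no bis-benzylic ether is present yet.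

## Roads not taken

Alternative 1: Ring F is cut at C3'=C4'. The unit A 4-ol would be esterified with a ring D benzoic acid whose ortho oxygen carries a 1-arylallyl group, and the Takai–Utimoto reagent (TiCl4, Zn, PbCl2, TMEDA, CH3CHBr2) would convert the allyl alkene into a titanium alkylidene that olefinates the ester carbonyl, giving enol ether A1.
- Merits: the link between the two hindered halves is made as an ester, the easiest possible coupling, with no ionisation risk, and ring F closes without acid. In this respect it is better than the iridium etherification of the chosen plan.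
- Weak points: A1 still lacks the C3' oxygen and both the C3' and C4' stereocentres. Hydroboration–oxidation adds H and OH syn and anti to the C2' aryl group, which gives 2,3-trans but places the new hydroxyl trans to the C4' ether oxygen, the opposite of the required 3,4-cis. Epoxidation routes pass through an acetal-like C4' that is likely to collapse. The excess low-valent titanium reagent would meet eight benzyl ethers, and unit A must already be complete, so ring A is not addressed.
- Comparison: the chosen plan sets C4' before the coupling and never touches it again; it pays for this with a harder ether-forming step.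

Alternative 2: Ring C is cut at O1–C2 and C3–C4. Fluoride would unmask a phenoxide, acetate would leave from the benzylic carbon to give an ortho-quinone methide bearing the unit B alkoxy group on the methide carbon, and (Z)-2-[4-(benzyloxy)phenyl]ethenyl acetate A2 would add across it to give A3.
- Merits: ring C and three stereocentres form in one step from an aromatic ring A, and the Z-alkene maps onto the 2,3-cis relationship. This road is much shorter than the chosen plan.
- Weak points: the precursor is a mixed acyl/alkyl acetal of a hindered secondary alcohol, which is hard to make and to keep. The required regiochemistry needs the styrene polarisation of A2 to override its enol-acetate polarisation, since the acetoxy carbon must bond to the methide carbon. The absolute configuration of three new centres would depend only on the remote chirality of unit B, and endo/exo selectivity decides the 3,4-relationship.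
- Comparison: the chosen plan is longer, but it sets every unit A centre by reagent control (aldol, iridium catalyst, SN2 inversion) and asks no facial selectivity of its key step.

Alternative 3: Ring F is cut at O1'–C2'. Under camphorsulfonic acid the ring D phenol would open a trans-epoxide at the benzylic carbon with inversion, giving A4 with a free C3' hydroxyl.
- Merits: the step is stereospecific and better precedented than a ring expansion; the chosen plan uses the same bond construction in step 5.
- Weak points: here the acid would act on a compound that already contains the ionisable bis-benzylic ether and a finished unit A. The C4' stereocentre and the epoxide would have to be built on an open chain attached to unit A, carrying valuable material through a long linear sequence. The benzylic activation that favours 6-endo over 5-exo opening also invites ionisation and loss of stereospecificity.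
- Comparison: the chosen plan performs this ring closure on the ketone-activated chalcone oxide before the coupling, where acid does no harm. Against the better precedent of this alternative it sets the built-in differentiation of O1 and an acid-free late stage.

Key step: step 23

## Route

Step 1
Reactants: 1 gallacetophenone
Product: 2 1-[3,4-bis(benzyloxy)-2-hydroxyphenyl]ethan-1-one
Conditions: BnBr (2.05 equiv), K2CO3, acetone, reflux
Reagents that add atoms: benzyl bromide, BrCc1ccccc1
Why: Williamson ether synthesis; the 2-hydroxyl is hydrogen-bonded to the acetyl group and is the least reactive of the three, so two equivalents of halide should alkylate O-4 and O-3 and leave it free.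

Step 2
Reactants: 2 1-[3,4-bis(benzyloxy)-2-hydroxyphenyl]ethan-1-one
Product: 3 1-[3,4-bis(benzyloxy)-2-(methoxymethoxy)phenyl]ethan-1-one
Conditions: MeOCH2Cl, K2CO3, acetone, reflux
Reagents that add atoms: chloromethyl methyl ether, COCCl
Why: O-alkylation of the remaining chelated phenol as its methoxymethyl acetal; masking it prevents flavanone and aurone formation in the basic steps that follow.

Step 3
Reactants: 3 1-[3,4-bis(benzyloxy)-2-(methoxymethoxy)phenyl]ethan-1-one; 4 4-(benzyloxy)benzaldehyde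
Product: 5 (E)-1-[3,4-bis(benzyloxy)-2-(methoxymethoxy)phenyl]-3-[4-(benzyloxy)phenyl]prop-2-en-1-one
Conditions: KOH, EtOH/H2O, rt
Reagents that add atoms: none
Why: Claisen–Schmidt condensation of a methyl ketone with a non-enolisable aldehyde; E1cB dehydration gives the conjugated E-alkene.

Step 4
Reactants: 5 (E)-1-[3,4-bis(benzyloxy)-2-(methoxymethoxy)phenyl]-3-[4-(benzyloxy)phenyl]prop-2-en-1-one
Product: 6 [3,4-bis(benzyloxy)-2-(methoxymethoxy)phenyl]{(2S,3R)-3-[4-(benzyloxy)phenyl]oxiran-2-yl}methanone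
Conditions: poly-D-leucine, urea–H2O2, DBU, THF, rt
Reagents that add atoms: hydrogen peroxide as its urea adduct, OO.NC(N)=O
Why: Juliá–Colonna epoxidation (nucleophilic epoxidation by hydroperoxide bound to the helical polypeptide); the D-polymer is the mirror image of the L-polymer that gives (2R,3S)-chalcone oxides, so the (2S,3R)-epoxide is expected, and the trans geometry follows from the E-alkene.

Step 5
Reactants: 6 [3,4-bis(benzyloxy)-2-(methoxymethoxy)phenyl]{(2S,3R)-3-[4-(benzyloxy)phenyl]oxiran-2-yl}methanone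
Product: 8 (2S,3S)-7,8-bis(benzyloxy)-2-[4-(benzyloxy)phenyl]-3-hydroxy-2,3-dihydro-4H-chromen-4-one, via free-phenol epoxide 7 (not isolated)
Conditions: HCl, MeOH/THF, 50 °C
Reagents that add atoms: none
Why: Acidic acetal cleavage frees the phenol, which opens the epoxide at the benzylic carbon in a 6-endo intramolecular epoxide opening with inversion (C2' becomes S), while the α-carbon keeps its oxygen and configuration as C3', giving the 2,3-trans 3-hydroxyflavanone.

Step 6
Reactants: 8 (2S,3S)-7,8-bis(benzyloxy)-2-[4-(benzyloxy)phenyl]-3-hydroxy-2,3-dihydro-4H-chromen-4-one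
Product: 9 (2S,3S)-3,7,8-tris(benzyloxy)-2-[4-(benzyloxy)phenyl]-2,3-dihydro-4H-chromen-4-one
Conditions: BnBr, Ag2O, CH2Cl2, rt, dark
Reagents that add atoms: benzyl bromide, BrCc1ccccc1
Why: Silver-oxide-promoted O-benzylation (Purdie-type alkylation) works without strong base, which a 3-hydroxyflavanone would answer with ring opening, epimerisation or dehydrogenation.

Step 7
Reactants: 9 (2S,3S)-3,7,8-tris(benzyloxy)-2-[4-(benzyloxy)phenyl]-2,3-dihydro-4H-chromen-4-one
Product: 10 (2S,3R,4R)-3,7,8-tris(benzyloxy)-2-[4-(benzyloxy)phenyl]-3,4-dihydro-2H-chromen-4-ol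
Conditions: LiBH(s-Bu)3 (L-Selectride), THF, −78 °C
Reagents that add atoms: none
Why: Diastereoselective ketone reduction by a bulky borohydride; on the half-chair with the 2-aryl and 3-benzyloxy groups equatorial the reagent should approach C4' equatorially, placing the new hydroxyl axial and cis to O-3' (4'R).

Step 8
Reactants: 11 2-(benzyloxy)acetyl chloride
Product: 12 S-ethyl 2-(benzyloxy)ethanethioate
Conditions: EtSH, pyridine, CH2Cl2, 0 °C → rt
Reagents that add atoms: ethanethiol, CCS
Why: Acyl substitution of the acid chloride by the thiol (thioesterification).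

Step 9
Reactants: 12 S-ethyl 2-(benzyloxy)ethanethioate
Product: 13 (Z)-{[2-(benzyloxy)-1-(ethylsulfanyl)ethenyl]oxy}trimethylsilane
Conditions: LiN(i-Pr)2, Me3SiCl, THF, −78 °C
Reagents that add atoms: chlorotrimethylsilane, C[Si](C)(C)Cl
Why: Kinetic enolisation and O-silylation; α-alkoxy thioesters give the Z silyl ketene thioacetal, the geometry that leads to anti adducts in the aldol that follows.

Step 10
Reactants: 13 (Z)-{[2-(benzyloxy)-1-(ethylsulfanyl)ethenyl]oxy}trimethylsilane; 4 4-(benzyloxy)benzaldehyde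
Product: 15 S-ethyl (2S,3S)-2-(benzyloxy)-3-[4-(benzyloxy)phenyl]-3-hydroxypropanethioate, via O-trimethylsilyl aldol adduct 14 (not isolated)
Conditions: Sn(OTf)2, (R)-1-ethyl-2-(piperidin-1-ylmethyl)pyrrolidine, Bu2Sn(OAc)2, CH2Cl2, −78 °C; then aq. HCl/THF
Reagents that add atoms: none
Why: Asymmetric Mukaiyama aldol addition mediated by tin triflate and a chiral diamine; coordination of the benzyloxy group to tin makes the addition anti-selective and the D-proline-derived diamine selects the aldehyde face, setting C2 and C3 of unit A as the (2S,3S)-anti adduct, and acidic work-up hydrolyses silyl ether 14.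

Step 11
Reactants: 15 S-ethyl (2S,3S)-2-(benzyloxy)-3-[4-(benzyloxy)phenyl]-3-hydroxypropanethioate
Product: 16 S-ethyl (2S,3S)-2-(benzyloxy)-3-[4-(benzyloxy)phenyl]-3-(TBS-oxy)propanethioate
Conditions: t-BuMe2SiOTf, 2,6-lutidine, CH2Cl2, −78 → 0 °C
Reagents that add atoms: tert-butyldimethylsilyl trifluoromethanesulfonate, CC(C)(C)[Si](C)(C)OS(=O)(=O)C(F)(F)F
Why: Silylation of a secondary alcohol with a silyl triflate; the silyl ether masks the only hydroxyl of the chain so that nothing nucleophilic meets the ketene of step 23.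

Step 12
Reactants: 16 S-ethyl (2S,3S)-2-(benzyloxy)-3-[4-(benzyloxy)phenyl]-3-(TBS-oxy)propanethioate
Product: 17 (2S,3S)-2-(benzyloxy)-3-[4-(benzyloxy)phenyl]-3-(TBS-oxy)propanal
Conditions: i-Bu2AlH, CH2Cl2, −78 °C; Rochelle salt
Reagents that add atoms: none
Why: Partial reduction of a thioester to the aldehyde by an aluminium hydride at low temperature, the thiohemiacetal aluminate surviving until work-up; the α-alkoxy aldehyde is used at once to avoid epimerisation.

Step 13
Reactants: 17 (2S,3S)-2-(benzyloxy)-3-[4-(benzyloxy)phenyl]-3-(TBS-oxy)propanal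
Product: 18 ethyl (2E,4R,5S)-4-(benzyloxy)-5-[4-(benzyloxy)phenyl]-5-(TBS-oxy)pent-2-enoate
Conditions: (EtO)2P(O)CH2CO2Et, LiCl, DBU, MeCN, 0 °C → rt
Reagents that add atoms: triethyl phosphonoacetate, CCOC(=O)CP(=O)(OCC)OCC
Why: Horner–Wadsworth–Emmons olefination under Masamune–Roush conditions, mild enough for the epimerisable α-benzyloxy aldehyde and E-selective.

Step 14
Reactants: 18 ethyl (2E,4R,5S)-4-(benzyloxy)-5-[4-(benzyloxy)phenyl]-5-(TBS-oxy)pent-2-enoate
Product: 19 (2E,4R,5S)-4-(benzyloxy)-5-[4-(benzyloxy)phenyl]-5-(TBS-oxy)pent-2-en-1-ol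
Conditions: i-Bu2AlH (2.2 equiv), CH2Cl2, −78 °C
Reagents that add atoms: none
Why: 1,2-Reduction of the unsaturated ester to the allylic alcohol by an aluminium hydride.

Step 15
Reactants: 19 (2E,4R,5S)-4-(benzyloxy)-5-[4-(benzyloxy)phenyl]-5-(TBS-oxy)pent-2-en-1-ol
Product: 20 (2E,4R,5S)-4-(benzyloxy)-5-[4-(benzyloxy)phenyl]-5-(TBS-oxy)pent-2-en-1-yl methyl carbonate
Conditions: ClCO2Me, pyridine, CH2Cl2, 0 °C
Reagents that add atoms: methyl chloroformate, COC(=O)Cl
Why: O-Acylation with a chloroformate installs the carbonate leaving group needed for allyliridium formation.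

Step 16
Reactants: 20 (2E,4R,5S)-4-(benzyloxy)-5-[4-(benzyloxy)phenyl]-5-(TBS-oxy)pent-2-en-1-yl methyl carbonate; 10 (2S,3R,4R)-3,7,8-tris(benzyloxy)-2-[4-(benzyloxy)phenyl]-3,4-dihydro-2H-chromen-4-ol
Product: 22 (3R,4R,5S)-4-(benzyloxy)-5-[4-(benzyloxy)phenyl]-5-(TBS-oxy)-3-(UB-O)pent-1-ene, via cuprous alkoxide 21 (not isolated)
Conditions: 10, LiN(SiMe3)2 then CuI, THF, 0 °C; then 20, [Ir(cod)Cl]2 (cat.), (Ra,R,R)-O,O'-(1,1'-binaphthalene-2,2'-diyl) N,N-bis(1-phenylethyl)phosphoramidite (cat., activated with n-PrNH2), THF, rt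
Reagents that add atoms: none
Why: Iridium-catalysed asymmetric allylic etherification with a copper alkoxide; the alkoxide attacks the substituted terminus of the allyliridium intermediate to give the branched ether, the ligand enantiomer is expected to fix C4 as R (the same sense as with aryl-substituted allyl carbonates and heteroatom nucleophiles), and because the bond is made at oxygen the cis C4' configuration of 10 is carried over unchanged.

Step 17
Reactants: 22 (3R,4R,5S)-4-(benzyloxy)-5-[4-(benzyloxy)phenyl]-5-(TBS-oxy)-3-(UB-O)pent-1-ene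
Product: 24 (2S,3R,4S)-3-(benzyloxy)-4-[4-(benzyloxy)phenyl]-4-(TBS-oxy)-2-(UB-O)butanal, via vicinal diol 23 (not isolated)
Conditions: OsO4 (cat.), NaIO4, 2,6-lutidine, dioxane/H2O, rt
Reagents that add atoms: osmium tetroxide, O=[Os](=O)(=O)=O (oxygen donor, regenerated by sodium periodate, [Na+].[O-]I(=O)(=O)=O)
Why: Lemieux–Johnson oxidation (dihydroxylation then periodate glycol cleavage, buffered with 2,6-lutidine) removes the terminal carbon and leaves the future C4a as an aldehyde under neutral conditions that spare the silyl ether and the bis-benzylic ether.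

Step 18
Reactants: 24 (2S,3R,4S)-3-(benzyloxy)-4-[4-(benzyloxy)phenyl]-4-(TBS-oxy)-2-(UB-O)butanal
Product: 25 (3R,4R,5S)-4-(benzyloxy)-5-[4-(benzyloxy)phenyl]-5-(TBS-oxy)-3-(UB-O)pent-1-yne
Conditions: dimethyl (1-diazo-2-oxopropyl)phosphonate, K2CO3, MeOH/THF, 0 °C → rt
Reagents that add atoms: dimethyl (1-diazo-2-oxopropyl)phosphonate, COP(=O)(OC)C(=[N+]=[N-])C(C)=O
Why: Seyferth–Gilbert homologation with the Ohira–Bestmann reagent converts the aldehyde into the terminal alkyne under mild carbonate base, conditions under which α-alkoxy aldehydes generally keep their configuration.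

Step 19
Reactants: 26 squaric acid
Product: 27 3,4-bis(benzyloxy)cyclobut-3-ene-1,2-dione (dibenzyl squarate)
Conditions: BnOH, toluene, reflux, Dean–Stark
Reagents that add atoms: benzyl alcohol, OCc1ccccc1
Why: Azeotropic esterification of the strongly acidic vinylogous acid with the alcohol.

Step 20
Reactants: 27 3,4-bis(benzyloxy)cyclobut-3-ene-1,2-dione
Product: 28 2,3-bis(benzyloxy)-4-hydroxycyclobut-2-en-1-one (racemic)
Conditions: LiAlH(Ot-Bu)3, THF, −78 °C; cold neutral work-up
Reagents that add atoms: none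
Why: Selective 1,2-reduction of one carbonyl of a squarate ester by a hindered aluminium hydride; the product is a vinylogous ester and resists a second hydride.

Step 21
Reactants: 28 2,3-bis(benzyloxy)-4-hydroxycyclobut-2-en-1-one
Product: 29 2,3-bis(benzyloxy)-4-chlorocyclobut-2-en-1-one (racemic)
Conditions: PPh3, CCl4, CH2Cl2, 0 °C; used without storage
Reagents that add atoms: tetrachloromethane, ClC(Cl)(Cl)Cl
Why: Appel reaction (alcohol to chloride through an alkoxyphosphonium ion) under neutral conditions; acid is avoided because it converts such hydroxycyclobutenones into cyclobutenediones.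

Step 22
Reactants: 25 (3R,4R,5S)-4-(benzyloxy)-5-[4-(benzyloxy)phenyl]-5-(TBS-oxy)-3-(UB-O)pent-1-yne; 29 2,3-bis(benzyloxy)-4-chlorocyclobut-2-en-1-one
Product: 31 2,3-bis(benzyloxy)-4-[(1E,3R,4R,5S)-4-(benzyloxy)-5-[4-(benzyloxy)phenyl]-5-(TBS-oxy)-3-(UB-O)pent-1-en-1-yl]cyclobut-2-en-1-one (both epimers at the ring sp3 carbon), via alkenylzirconocene 30 (not isolated)
Conditions: 25, Cp2Zr(H)Cl, THF, rt; then 29, Pd(PPh3)4 (5 mol%), THF, 0 °C → rt
Reagents that add atoms: none
Why: Hydrozirconation of the terminal alkyne (syn addition, zirconium on the terminal carbon) gives E-alkenylzirconocene 30, which couples with the allylic α-keto chloride under zerovalent palladium, the known cross-coupling of 4-chlorocyclobutenones with alkenylzirconium reagents; the new ring stereocentre forms unselectively and is erased in step 23.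

Step 23
Reactants: 31 2,3-bis(benzyloxy)-4-[(1E,3R,4R,5S)-4-(benzyloxy)-5-[4-(benzyloxy)phenyl]-5-(TBS-oxy)-3-(UB-O)pent-1-en-1-yl]cyclobut-2-en-1-one
Product: 34 2,3-bis(benzyloxy)-6-[(1R,2R,3S)-2-(benzyloxy)-3-[4-(benzyloxy)phenyl]-3-(TBS-oxy)-1-(UB-O)propyl]phenol, via dienylketene 32 (not isolated), via cyclohexa-2,4-dienone 33 (not isolated)
Conditions: toluene (0.01 M), 100 °C, argon
Reagents that add atoms: none
Why: Heating opens the strained cyclobutenone by a reversible conrotatory 4π electrocyclic ring opening to dienylketenes, and both ring epimers of 31 converge. Only isomer 32, in which the alkenyl group has turned inward so that the ketene and the alkene are cis about the new double bond, can cyclise; the outward isomer recloses and is recycled. A disrotatory 6π electrocyclisation then joins the ketene carbon to the far alkene carbon, forming C8a–C4a and closing ring A as dienone 33, and enolisation aromatises it to 34. The closest known reaction type is the thermal rearrangement of 4-alkenyl- and 4-arylcyclobutenones made by cross-coupling of 4-chlorocyclobutenones, the same cascade as the second half of the Danheiser benzannulation and as the Moore rearrangement. No stereocentre is created, since the sp3 carbon of 33 is lost on aromatisation and C2, C3 and C4 lie outside the pericyclic array. Regiochemistry is fixed by connectivity: the ketene oxygen becomes O1 as the only free phenol, the squarate oxygens become the C8 and C7 benzyl ethers and the alkene carbons become C5 and C4a. The selectivity needed is chemoselectivity of the ketene, secured by the absence of any free hydroxyl in 31 and by high dilution, which disfavours acylation of the hindered product phenol. Neutral conditions and the lowest workable temperature are chosen so that the ortho-hydroxybenzyl ether of 34 does not expel unit B.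

Step 24
Reactants: 34 2,3-bis(benzyloxy)-6-[(1R,2R,3S)-2-(benzyloxy)-3-[4-(benzyloxy)phenyl]-3-(TBS-oxy)-1-(UB-O)propyl]phenol
Product: 35 2,3-bis(benzyloxy)-6-[(1R,2S,3S)-2-(benzyloxy)-3-[4-(benzyloxy)phenyl]-3-hydroxy-1-(UB-O)propyl]phenol
Conditions: Bu4NF, AcOH, THF, 0 °C → rt
Reagents that add atoms: none
Why: Fluoride-mediated desilylation; acetic acid buffering keeps the ortho-hydroxybenzyl ether from base-induced loss of unit B (the change of the C2 descriptor of the propyl chain is only a change of priorities).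

Step 25
Reactants: 35 2,3-bis(benzyloxy)-6-[(1R,2S,3S)-2-(benzyloxy)-3-[4-(benzyloxy)phenyl]-3-hydroxy-1-(UB-O)propyl]phenol
Product: 36 (2R,3R,4R)-3,7,8-tris(benzyloxy)-2-[4-(benzyloxy)phenyl]-4-(UB-O)-3,4-dihydro-2H-chromene
Conditions: PPh3, DIAD, toluene/THF, 0 °C
Reagents that add atoms: none
Why: Intramolecular Mitsunobu etherification; the benzylic hydroxyl is activated as its oxyphosphonium ion and displaced by phenol O1 in a 6-exo-tet SN2 closure with inversion, turning the anti C2/C3 relationship of the chain into the 2,3-cis ring (2R), and low temperature in a weakly polar medium is chosen to keep the p-alkoxybenzylic centre from ionising.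

Step 26
Reactants: 36 (2R,3R,4R)-3,7,8-tris(benzyloxy)-2-[4-(benzyloxy)phenyl]-4-(UB-O)-3,4-dihydro-2H-chromene
Product: 37 (2R,3R,4R)-2-(4-hydroxyphenyl)-4-{[(2S,3R,4R)-3,7,8-trihydroxy-2-(4-hydroxyphenyl)-3,4-dihydro-2H-chromen-4-yl]oxy}-3,4-dihydro-2H-chromene-3,7,8-triol
Conditions: H2 (1 atm), Pd(OH)2/C, EtOAc/MeOH, rt
Reagents that add atoms: none
Why: Catalytic hydrogenolysis of the eight benzyl ethers; the ring-embedded secondary benzylic C–O bonds (C2–O1, C2'–O1' and the C4–O–C4' ether) should cleave far more slowly than primary benzyl ethers, as in the debenzylation of benzylated flavan-3-ols, and the neutral solvent avoids ionisation of the ether.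

## Compound list

1 | gallacetophenone, 1-(2,3,4-trihydroxyphenyl)ethan-1-one | CC(=O)c1ccc(O)c(O)c1O | starting material
2 | 1-[3,4-bis(benzyloxy)-2-hydroxyphenyl]ethan-1-one | CC(=O)c1ccc(OCc2ccccc2)c(OCc2ccccc2)c1O | intermediate
3 | 1-[3,4-bis(benzyloxy)-2-(methoxymethoxy)phenyl]ethan-1-one | CC(=O)c1ccc(OCc2ccccc2)c(OCc2ccccc2)c1OCOC | intermediate
4 | 4-(benzyloxy)benzaldehyde | O=Cc1ccc(OCc2ccccc2)cc1 | starting material
5 | (E)-1-[3,4-bis(benzyloxy)-2-(methoxymethoxy)phenyl]-3-[4-(benzyloxy)phenyl]prop-2-en-1-one | O=C(/C=C/c1ccc(OCc2ccccc2)cc1)c1ccc(OCc2ccccc2)c(OCc2ccccc2)c1OCOC | intermediate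
6 | [3,4-bis(benzyloxy)-2-(methoxymethoxy)phenyl]{(2S,3R)-3-[4-(benzyloxy)phenyl]oxiran-2-yl}methanone | O=C([C@H]1O[C@@H]1c1ccc(OCc2ccccc2)cc1)c1ccc(OCc2ccccc2)c(OCc2ccccc2)c1OCOC | intermediate
7 | [3,4-bis(benzyloxy)-2-hydroxyphenyl]{(2S,3R)-3-[4-(benzyloxy)phenyl]oxiran-2-yl}methanone (not isolated) | O=C([C@H]1O[C@@H]1c1ccc(OCc2ccccc2)cc1)c1ccc(OCc2ccccc2)c(OCc2ccccc2)c1O | intermediate
8 | (2S,3S)-7,8-bis(benzyloxy)-2-[4-(benzyloxy)phenyl]-3-hydroxy-2,3-dihydro-4H-chromen-4-one | O=C1c2ccc(OCc3ccccc3)c(OCc3ccccc3)c2O[C@@H](c2ccc(OCc3ccccc3)cc2)[C@@H]1O | intermediate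
9 | (2S,3S)-3,7,8-tris(benzyloxy)-2-[4-(benzyloxy)phenyl]-2,3-dihydro-4H-chromen-4-one | O=C1c2ccc(OCc3ccccc3)c(OCc3ccccc3)c2O[C@@H](c2ccc(OCc3ccccc3)cc2)[C@@H]1OCc1ccccc1 | intermediate
10 | (2S,3R,4R)-3,7,8-tris(benzyloxy)-2-[4-(benzyloxy)phenyl]-3,4-dihydro-2H-chromen-4-ol | O[C@@H]1c2ccc(OCc3ccccc3)c(OCc3ccccc3)c2O[C@@H](c2ccc(OCc3ccccc3)cc2)[C@@H]1OCc1ccccc1 | intermediate
11 | 2-(benzyloxy)acetyl chloride | O=C(Cl)COCc1ccccc1 | starting material
12 | S-ethyl 2-(benzyloxy)ethanethioate | CCSC(=O)COCc1ccccc1 | intermediate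
13 | (Z)-{[2-(benzyloxy)-1-(ethylsulfanyl)ethenyl]oxy}trimethylsilane | CCS/C(O[Si](C)(C)C)=C\OCc1ccccc1 | intermediate
14 | S-ethyl (2S,3S)-2-(benzyloxy)-3-[4-(benzyloxy)phenyl]-3-[(trimethylsilyl)oxy]propanethioate (not isolated) | CCSC(=O)[C@@H](OCc1ccccc1)[C@@H](O[Si](C)(C)C)c1ccc(OCc2ccccc2)cc1 | intermediate
15 | S-ethyl (2S,3S)-2-(benzyloxy)-3-[4-(benzyloxy)phenyl]-3-hydroxypropanethioate | CCSC(=O)[C@@H](OCc1ccccc1)[C@@H](O)c1ccc(OCc2ccccc2)cc1 | intermediate
16 | S-ethyl (2S,3S)-2-(benzyloxy)-3-[4-(benzyloxy)phenyl]-3-(TBS-oxy)propanethioate | CCSC(=O)[C@@H](OCc1ccccc1)[C@@H](O[Si](C)(C)C(C)(C)C)c1ccc(OCc2ccccc2)cc1 | intermediate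
17 | (2S,3S)-2-(benzyloxy)-3-[4-(benzyloxy)phenyl]-3-(TBS-oxy)propanal | O=C[C@@H](OCc1ccccc1)[C@@H](O[Si](C)(C)C(C)(C)C)c1ccc(OCc2ccccc2)cc1 | intermediate
18 | ethyl (2E,4R,5S)-4-(benzyloxy)-5-[4-(benzyloxy)phenyl]-5-(TBS-oxy)pent-2-enoate | CCOC(=O)/C=C/[C@@H](OCc1ccccc1)[C@@H](O[Si](C)(C)C(C)(C)C)c1ccc(OCc2ccccc2)cc1 | intermediate
19 | (2E,4R,5S)-4-(benzyloxy)-5-[4-(benzyloxy)phenyl]-5-(TBS-oxy)pent-2-en-1-ol | OC/C=C/[C@@H](OCc1ccccc1)[C@@H](O[Si](C)(C)C(C)(C)C)c1ccc(OCc2ccccc2)cc1 | intermediate
20 | (2E,4R,5S)-4-(benzyloxy)-5-[4-(benzyloxy)phenyl]-5-(TBS-oxy)pent-2-en-1-yl methyl carbonate | COC(=O)OC/C=C/[C@@H](OCc1ccccc1)[C@@H](O[Si](C)(C)C(C)(C)C)c1ccc(OCc2ccccc2)cc1 | intermediate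
21 | cuprous alkoxide of 10, configuration unchanged (not isolated) | [Cu]O[C@@H]1c2ccc(OCc3ccccc3)c(OCc3ccccc3)c2O[C@@H](c2ccc(OCc3ccccc3)cc2)[C@@H]1OCc1ccccc1 | intermediate
22 | (3R,4R,5S)-4-(benzyloxy)-5-[4-(benzyloxy)phenyl]-5-(TBS-oxy)-3-(UB-O)pent-1-ene | C=C[C@@H](O[C@@H]5c6ccc(OCc7ccccc7)c(OCc7ccccc7)c6O[C@@H](c6ccc(OCc7ccccc7)cc6)[C@@H]5OCc5ccccc5)[C@@H](OCc1ccccc1)[C@@H](O[Si](C)(C)C(C)(C)C)c1ccc(OCc2ccccc2)cc1 | intermediate
23 | (3R,4R,5S)-4-(benzyloxy)-5-[4-(benzyloxy)phenyl]-5-(TBS-oxy)-3-(UB-O)pentane-1,2-diol, both C2 epimers (not isolated) | OCC(O)[C@@H](O[C@@H]5c6ccc(OCc7ccccc7)c(OCc7ccccc7)c6O[C@@H](c6ccc(OCc7ccccc7)cc6)[C@@H]5OCc5ccccc5)[C@@H](OCc1ccccc1)[C@@H](O[Si](C)(C)C(C)(C)C)c1ccc(OCc2ccccc2)cc1 | intermediate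
24 | (2S,3R,4S)-3-(benzyloxy)-4-[4-(benzyloxy)phenyl]-4-(TBS-oxy)-2-(UB-O)butanal | O=C[C@@H](O[C@@H]5c6ccc(OCc7ccccc7)c(OCc7ccccc7)c6O[C@@H](c6ccc(OCc7ccccc7)cc6)[C@@H]5OCc5ccccc5)[C@@H](OCc1ccccc1)[C@@H](O[Si](C)(C)C(C)(C)C)c1ccc(OCc2ccccc2)cc1 | intermediate
25 | (3R,4R,5S)-4-(benzyloxy)-5-[4-(benzyloxy)phenyl]-5-(TBS-oxy)-3-(UB-O)pent-1-yne | C#C[C@@H](O[C@@H]5c6ccc(OCc7ccccc7)c(OCc7ccccc7)c6O[C@@H](c6ccc(OCc7ccccc7)cc6)[C@@H]5OCc5ccccc5)[C@@H](OCc1ccccc1)[C@@H](O[Si](C)(C)C(C)(C)C)c1ccc(OCc2ccccc2)cc1 | intermediate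
26 | squaric acid, 3,4-dihydroxycyclobut-3-ene-1,2-dione | O=C1C(O)=C(O)C1=O | starting material
27 | 3,4-bis(benzyloxy)cyclobut-3-ene-1,2-dione | O=C1C(OCc2ccccc2)=C(OCc2ccccc2)C1=O | intermediate
28 | 2,3-bis(benzyloxy)-4-hydroxycyclobut-2-en-1-one (racemic) | O=C1C(OCc2ccccc2)=C(OCc2ccccc2)C1O | intermediate
29 | 2,3-bis(benzyloxy)-4-chlorocyclobut-2-en-1-one (racemic) | O=C1C(OCc2ccccc2)=C(OCc2ccccc2)C1Cl | intermediate
30 | chloridobis(cyclopentadienyl)[(1E,3R,4R,5S)-4-(benzyloxy)-5-[4-(benzyloxy)phenyl]-5-(TBS-oxy)-3-(UB-O)pent-1-en-1-yl]zirconium (not isolated) | Cl[Zr](C1C=CC=C1)(C1C=CC=C1)/C=C/[C@@H](O[C@@H]5c6ccc(OCc7ccccc7)c(OCc7ccccc7)c6O[C@@H](c6ccc(OCc7ccccc7)cc6)[C@@H]5OCc5ccccc5)[C@@H](OCc1ccccc1)[C@@H](O[Si](C)(C)C(C)(C)C)c1ccc(OCc2ccccc2)cc1 | intermediate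
31 | 2,3-bis(benzyloxy)-4-[(1E,3R,4R,5S)-4-(benzyloxy)-5-[4-(benzyloxy)phenyl]-5-(TBS-oxy)-3-(UB-O)pent-1-en-1-yl]cyclobut-2-en-1-one, both epimers at the ring sp3 carbon | O=C1C(OCc2ccccc2)=C(OCc2ccccc2)C1/C=C/[C@@H](O[C@@H]5c6ccc(OCc7ccccc7)c(OCc7ccccc7)c6O[C@@H](c6ccc(OCc7ccccc7)cc6)[C@@H]5OCc5ccccc5)[C@@H](OCc1ccccc1)[C@@H](O[Si](C)(C)C(C)(C)C)c1ccc(OCc2ccccc2)cc1 | intermediate
32 | (3E,5E,7R,8R,9S)-2,3,8-tris(benzyloxy)-9-[4-(benzyloxy)phenyl]-9-(TBS-oxy)-7-(UB-O)nona-1,3,5-trien-1-one (not isolated) | O=C=C(OCc1ccccc1)\C(OCc1ccccc1)=C/C=C/[C@@H](O[C@@H]5c6ccc(OCc7ccccc7)c(OCc7ccccc7)c6O[C@@H](c6ccc(OCc7ccccc7)cc6)[C@@H]5OCc5ccccc5)[C@@H](OCc1ccccc1)[C@@H](O[Si](C)(C)C(C)(C)C)c1ccc(OCc2ccccc2)cc1 | intermediate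
33 | 2,3-bis(benzyloxy)-6-[(1R,2R,3S)-2-(benzyloxy)-3-[4-(benzyloxy)phenyl]-3-(TBS-oxy)-1-(UB-O)propyl]cyclohexa-2,4-dien-1-one, both C6 epimers (not isolated) | O=C1C(OCc2ccccc2)=C(OCc2ccccc2)C=CC1[C@@H](O[C@@H]5c6ccc(OCc7ccccc7)c(OCc7ccccc7)c6O[C@@H](c6ccc(OCc7ccccc7)cc6)[C@@H]5OCc5ccccc5)[C@@H](OCc1ccccc1)[C@@H](O[Si](C)(C)C(C)(C)C)c1ccc(OCc2ccccc2)cc1 | intermediate
34 | 2,3-bis(benzyloxy)-6-[(1R,2R,3S)-2-(benzyloxy)-3-[4-(benzyloxy)phenyl]-3-(TBS-oxy)-1-(UB-O)propyl]phenol | Oc1c(OCc2ccccc2)c(OCc2ccccc2)ccc1[C@@H](O[C@@H]5c6ccc(OCc7ccccc7)c(OCc7ccccc7)c6O[C@@H](c6ccc(OCc7ccccc7)cc6)[C@@H]5OCc5ccccc5)[C@@H](OCc1ccccc1)[C@@H](O[Si](C)(C)C(C)(C)C)c1ccc(OCc2ccccc2)cc1 | intermediate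
35 | 2,3-bis(benzyloxy)-6-[(1R,2S,3S)-2-(benzyloxy)-3-[4-(benzyloxy)phenyl]-3-hydroxy-1-(UB-O)propyl]phenol | Oc1c(OCc2ccccc2)c(OCc2ccccc2)ccc1[C@@H](O[C@@H]5c6ccc(OCc7ccccc7)c(OCc7ccccc7)c6O[C@@H](c6ccc(OCc7ccccc7)cc6)[C@@H]5OCc5ccccc5)[C@@H](OCc1ccccc1)[C@@H](O)c1ccc(OCc2ccccc2)cc1 | intermediate
36 | (2R,3R,4R)-3,7,8-tris(benzyloxy)-2-[4-(benzyloxy)phenyl]-4-(UB-O)-3,4-dihydro-2H-chromene | c1ccccc1COc1ccc([C@H]2Oc3c(ccc(OCc4ccccc4)c3OCc3ccccc3)[C@@H](O[C@@H]5c6ccc(OCc7ccccc7)c(OCc7ccccc7)c6O[C@@H](c6ccc(OCc7ccccc7)cc6)[C@@H]5OCc5ccccc5)[C@H]2OCc2ccccc2)cc1 | intermediate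
37 | (2R,3R,4R)-2-(4-hydroxyphenyl)-4-{[(2S,3R,4R)-3,7,8-trihydroxy-2-(4-hydroxyphenyl)-3,4-dihydro-2H-chromen-4-yl]oxy}-3,4-dihydro-2H-chromene-3,7,8-triol | Oc1ccc([C@H]2Oc3c(ccc(O)c3O)[C@@H](O[C@@H]3c4ccc(O)c(O)c4O[C@@H](c4ccc(O)cc4)[C@@H]3O)[C@H]2O)cc1 | target

## Step count, longest linear sequence and least certain steps

Total: 26 steps. Longest linear sequence: 16 steps (steps 8–18 and 22–26, from 2-(benzyloxy)acetyl chloride 11).

Step 23 (key step). The ring opening may favour outward rotation of the alkenyl group, so that turnover to 34 is slow and long heating is needed. During that time the ketene can be acylated by the product phenol or can dimerise, and the ortho-hydroxybenzyl ether of 34 can lose unit B thermally through an ortho-quinone methide. The fallback changes to the hydroxy-substituted (Moore) series, in which the hydroxyl group turns outward and places the alkene inward. It sets out from alkyne 25 and squarate 27. Hydrozirconation of 25 and iodination give (1E,3R,4R,5S)-4-(benzyloxy)-5-[4-(benzyloxy)phenyl]-1-iodo-5-(TBS-oxy)-3-(UB-O)pent-1-ene F1. Iodine–lithium exchange with t-BuLi and 1,2-addition to 27 give 2,3-bis(benzyloxy)-4-hydroxy-4-[that pentenyl]cyclobut-2-en-1-one F2. Heating F2 gives 2,3-bis(benzyloxy)-5-[(1R,2R,3S)-2-(benzyloxy)-3-[4-(benzyloxy)phenyl]-3-(TBS-oxy)-1-(UB-O)propyl]benzene-1,4-diol F3, which carries an extra hydroxyl on C6. Triflation of this unhindered hydroxyl (PhNTf2, Et3N) gives 2,3-bis(benzyloxy)-4-hydroxy-5-[the same propyl]phenyl trifluoromethanesulfonate F4, and formate reduction (Pd(OAc)2, dppf, Et3N, HCO2H) returns to the route at 34.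

Step 16. The hindered secondary alkoxide may react too slowly with the branched allyliridium intermediate, and branched/linear selectivity or catalyst control at C4 may suffer from a mismatched pairing with the C3 stereocentre. The fallback forms the ether by reductive etherification and sets out from aldehyde 17 and ketone 9. Vinylmagnesium bromide adds to 17 in THF at −78 °C without a chelating additive (Felkin–Anh, anti) to give (3R,4R,5S)-4-(benzyloxy)-5-[4-(benzyloxy)phenyl]-5-(TBS-oxy)pent-1-en-3-ol F5, which is silylated to its trimethylsilyl ether F6. F6 is condensed with 9 under TMSOTf catalysis and the oxocarbenium ion is reduced with Et3SiH at −78 °C. Hydride, like other nucleophiles at flavan-4-yl cations, should enter trans to the C3' oxygen, which leaves the ether oxygen cis, and the sequence returns at 22.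

Step 21. Activation of the hydroxyl may lead to ionisation to the dialkoxycyclobutenyl cation and loss of a benzyl group to chloride, giving the cyclobutenedione instead of 29. The fallback abandons the halide and sets out from 28: methyl chloroformate and pyridine give 2,3-bis(benzyloxy)-4-oxocyclobut-2-en-1-yl methyl carbonate F7, which has no nucleophilic counter-ion and is ionised only by zerovalent palladium. Allylic substitution of F7 by alkenylzirconocene 30 under Pd(PPh3)4 returns at 31.

Step 22. The chloride may decompose before oxidative addition, transmetalation from the hindered alkenylzirconocene may be slow, and the skipped enone of 31 may isomerise into conjugation. The fallback makes the alkene by metathesis and sets out from 29 and alkene 22. Stille coupling of 29 with tributyl(vinyl)stannane ((PhCN)2PdCl2, tri(2-furyl)phosphine) gives 2,3-bis(benzyloxy)-4-ethenylcyclobut-2-en-1-one F8. Cross metathesis of F8 with 22 (second-generation Hoveyda–Grubbs catalyst, CH2Cl2, 40 °C) returns at 31 and bypasses steps 17 and 18.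

Step 25. The activated p-alkoxybenzylic centre may ionise, which would erode the inversion and give the 2,3-trans ring, or may eliminate. The fallback sets C2 by hydride delivery and sets out from 35. MnO2 oxidises the benzylic alcohol to (2R,3R)-2-(benzyloxy)-1-[4-(benzyloxy)phenyl]-3-[3,4-bis(benzyloxy)-2-hydroxyphenyl]-3-(UB-O)propan-1-one F9, which closes to its cyclic hemiketal. Reduction with Et3SiH and TMSOTf at −78 °C should deliver hydride to the 2-aryl oxocarbenium ion anti to the C3 benzyloxy group, giving the 2,3-cis ring and returning at 36.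

Step 7. Facial selectivity may be poor, because a chromanone has only one axial hydrogen to hinder axial attack, and the 3,4-trans alcohol may form. The fallback replaces substrate control by catalyst control and runs from 9 to 10: Noyori-type asymmetric transfer hydrogenation with RuCl[(S,S)-TsDPEN](p-cymene) and HCO2H/Et3N, the enantiomer expected to give the 4'R alcohol. No new compound is involved.

The final hydrogenolysis is judged less uncertain than these, because the benzylic C–O bonds that must survive are ring-embedded and secondary, like those that survive debenzylation of flavan-3-ols.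

## Further compounds

F1 | step 23 | (1E,3R,4R,5S)-4-(benzyloxy)-5-[4-(benzyloxy)phenyl]-1-iodo-5-(TBS-oxy)-3-(UB-O)pent-1-ene | I/C=C/[C@@H](O[C@@H]5c6ccc(OCc7ccccc7)c(OCc7ccccc7)c6O[C@@H](c6ccc(OCc7ccccc7)cc6)[C@@H]5OCc5ccccc5)[C@@H](OCc1ccccc1)[C@@H](O[Si](C)(C)C(C)(C)C)c1ccc(OCc2ccccc2)cc1
F2 | step 23 | 2,3-bis(benzyloxy)-4-hydroxy-4-[(1E,3R,4R,5S)-4-(benzyloxy)-5-[4-(benzyloxy)phenyl]-5-(TBS-oxy)-3-(UB-O)pent-1-en-1-yl]cyclobut-2-en-1-one | O=C1C(OCc2ccccc2)=C(OCc2ccccc2)C1(O)/C=C/[C@@H](O[C@@H]5c6ccc(OCc7ccccc7)c(OCc7ccccc7)c6O[C@@H](c6ccc(OCc7ccccc7)cc6)[C@@H]5OCc5ccccc5)[C@@H](OCc1ccccc1)[C@@H](O[Si](C)(C)C(C)(C)C)c1ccc(OCc2ccccc2)cc1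
F3 | step 23 | 2,3-bis(benzyloxy)-5-[(1R,2R,3S)-2-(benzyloxy)-3-[4-(benzyloxy)phenyl]-3-(TBS-oxy)-1-(UB-O)propyl]benzene-1,4-diol | Oc1c(OCc2ccccc2)c(OCc2ccccc2)c(O)cc1[C@@H](O[C@@H]5c6ccc(OCc7ccccc7)c(OCc7ccccc7)c6O[C@@H](c6ccc(OCc7ccccc7)cc6)[C@@H]5OCc5ccccc5)[C@@H](OCc1ccccc1)[C@@H](O[Si](C)(C)C(C)(C)C)c1ccc(OCc2ccccc2)cc1
F4 | step 23 | 2,3-bis(benzyloxy)-4-hydroxy-5-[(1R,2R,3S)-2-(benzyloxy)-3-[4-(benzyloxy)phenyl]-3-(TBS-oxy)-1-(UB-O)propyl]phenyl trifluoromethanesulfonate | Oc1c(OCc2ccccc2)c(OCc2ccccc2)c(OS(=O)(=O)C(F)(F)F)cc1[C@@H](O[C@@H]5c6ccc(OCc7ccccc7)c(OCc7ccccc7)c6O[C@@H](c6ccc(OCc7ccccc7)cc6)[C@@H]5OCc5ccccc5)[C@@H](OCc1ccccc1)[C@@H](O[Si](C)(C)C(C)(C)C)c1ccc(OCc2ccccc2)cc1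
F5 | step 16 | (3R,4R,5S)-4-(benzyloxy)-5-[4-(benzyloxy)phenyl]-5-(TBS-oxy)pent-1-en-3-ol | C=C[C@@H](O)[C@@H](OCc1ccccc1)[C@@H](O[Si](C)(C)C(C)(C)C)c1ccc(OCc2ccccc2)cc1
F6 | step 16 | (3R,4R,5S)-4-(benzyloxy)-5-[4-(benzyloxy)phenyl]-5-(TBS-oxy)-3-[(trimethylsilyl)oxy]pent-1-ene | C=C[C@@H](O[Si](C)(C)C)[C@@H](OCc1ccccc1)[C@@H](O[Si](C)(C)C(C)(C)C)c1ccc(OCc2ccccc2)cc1
F7 | step 21 | 2,3-bis(benzyloxy)-4-oxocyclobut-2-en-1-yl methyl carbonate | COC(=O)OC1C(OCc2ccccc2)=C(OCc2ccccc2)C1=O
F8 | step 22 | 2,3-bis(benzyloxy)-4-ethenylcyclobut-2-en-1-one | C=CC1C(OCc2ccccc2)=C(OCc2ccccc2)C1=O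
F9 | step 25 | (2R,3R)-2-(benzyloxy)-1-[4-(benzyloxy)phenyl]-3-[3,4-bis(benzyloxy)-2-hydroxyphenyl]-3-(UB-O)propan-1-one | Oc1c(OCc2ccccc2)c(OCc2ccccc2)ccc1[C@@H](O[C@@H]5c6ccc(OCc7ccccc7)c(OCc7ccccc7)c6O[C@@H](c6ccc(OCc7ccccc7)cc6)[C@@H]5OCc5ccccc5)[C@@H](OCc1ccccc1)C(=O)c1ccc(OCc2ccccc2)cc1
F0 | step 7 | none | none
A1 | alternative 1 | ring F enol ether: perbenzylated unit A (configured as in 36) bound through O-4 to C4' of 7,8-bis(benzyloxy)-2-[4-(benzyloxy)phenyl]-2H-chromene (C2' configured as in the target) | c9ccccc9COc1ccc([C@H]2Oc3c(ccc(OCc9ccccc9)c3OCc9ccccc9)[C@@H](OC3=C[C@H](c4ccc(OCc9ccccc9)cc4)Oc4c(OCc9ccccc9)c(OCc9ccccc9)ccc34)[C@H]2OCc9ccccc9)cc1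
A2 | alternative 2 | (Z)-2-[4-(benzyloxy)phenyl]ethenyl acetate | CC(=O)O/C=C\c1ccc(OCc2ccccc2)cc1
A3 | alternative 2 | 3-O-acetyl heptabenzyl ether of 37 (acetate on C3 of unit A) | c9ccccc9COc1ccc([C@H]2Oc3c(ccc(OCc9ccccc9)c3OCc9ccccc9)[C@@H](O[C@@H]3c4ccc(OCc9ccccc9)c(OCc9ccccc9)c4O[C@@H](c4ccc(OCc9ccccc9)cc4)[C@@H]3OCc9ccccc9)[C@H]2OC(C)=O)cc1
A4 | alternative 3 | heptabenzyl ether of 37 with free C3' hydroxyl | c9ccccc9COc1ccc([C@H]2Oc3c(ccc(OCc9ccccc9)c3OCc9ccccc9)[C@@H](O[C@@H]3c4ccc(OCc9ccccc9)c(OCc9ccccc9)c4O[C@@H](c4ccc(OCc9ccccc9)cc4)[C@@H]3O)[C@H]2OCc9ccccc9)cc1
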